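Per minute is the unit in which the meeting on these two flasks reckoned its constants.

| setting | zeta | beta |
|---|---|---|
| substrate | 0.050 M | 0.050 M |
| first nucleophile | 0.0550 M | 0.0550 M |
| second nucleophile | 0.0450 M | 0.0450 M |
| temperature | 0 °C | −20 °C |
| time | 10 h | 10 h |

    substrate → intermediate (k1 = 0.20 min⁻¹, Ea1 = 79.0 kJ mol⁻¹)
    first nucleophile + intermediate → target (k2 = 11 M⁻¹ min⁻¹, Ea2 = 35.0 kJ mol⁻¹)
    second nucleophile + intermediate → other capture product (k3 = 4.1 M⁻¹ min⁻¹, Ea3 = 54.0 kJ mol⁻¹)
    intermediate → solvolysis product (k4 = 0.51 min⁻¹, Ea4 = 72.0 kJ mol⁻¹)
    second nucleophile → decomposition product (k5 = 1.3 × 10⁻⁵ min⁻¹, Ea5 = 100 kJ mol⁻¹)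
    first nucleophile → decomposed reagent (k6 = 0.051 min⁻¹, Ea6 = 74.0 kJ mol⁻¹)
    (constants at −20 °C)

* the flask that comes out highest in share of target in all that became target or other capture product or solvolysis product, or "all alike" when all lie within 1.5 percentage points (zeta / beta / all alike)
* share of target in all that became target or other capture product or solvolysis product, zeta
* share of target in all that became target or other capture product or solvolysis product, beta

- the list of constants is for −20 °C, to be carried to other temperatures by the activation energies

The chair asked first for the constants of zeta. The first speaker took the factor by which solvolysis speeds up from beta to zeta, 12, and raised it for each other step to that step's activation energy over the solvolysis one. So in zeta the substrate opens at 3.12 min⁻¹, capture by the first nucleophile has 37.2 M⁻¹ min⁻¹, capture by the second nucleophile has 26.8 M⁻¹ min⁻¹, solvolysis has 6.24 min⁻¹, and the first nucleophile decomposes at 0.669 min⁻¹.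

The same speaker then treated the intermediate as a thing with exits. Each capture exit runs at its constant times c(nucleophile), solvolysis runs at its constant, and the target's share, the selectivity, is the first exit over their sum. With full charges that gave 21.5% for zeta and 46.6% for beta.

I objected that the first nucleophile does not stay at its charge. In zeta decomposition gives it a lifetime of 1.49 min and opening gives the substrate one of 0.320 min, so the reagent decays more slowly than the substrate.

Averaged over the moments at which intermediate is born, the part of the first nucleophile that decomposition has spared is its survival, the substrate's constant over the sum of that constant and the decomposition constant: 82.4% in zeta, and 79.7% in beta.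

The chair added that capture uses up the first nucleophile as well, so c(first nucleophile) should on average, as an estimate, also lose 0.5 of the target made. With both corrections I committed to 16.9% for zeta and 34.7% for beta, so beta stands higher.

The forecast said 16.5% for zeta, a little under mine, and 35% for beta, with beta highest, on the ground that “The intermediate's solvolysis and the first nucleophile's decomposition both have higher activation energies than target capture”.

The flasks gave 16.1% in zeta and 34.6% in beta, so beta came out highest, and zeta's substrate reached half conversion after 0.222 min. Zeta's survival of 82.4% holds no charge in its formula, so it carries to a neighbour of zeta charged with 0.22 M of first nucleophile, other charges and the time held, where the same reckoning gives 45.8%. That neighbour gave 44.4%.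

(The constants were drawn at random within sensible limits, and the outcome is calculated.)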